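The reckoning here follows the nucleophile and sets the free base aside: at 5.00 d the electrophile of the north-east run (1.8 equiv of free base) and of the south run (9.5 equiv) differ by 1.7 percentage points, less than the 5 points that counts as a change.

common to all: electrophile 20 mM

|  | nucleophile | free base | remark | time |
|---|---|---|---|---|
| north-east | 0.80 equiv | 1.8 equiv | run made earlier |  |
| south | 0.80 equiv | 9.5 equiv | run made earlier |  |
| zeta | 0.800 equiv | 3.00 equiv |  | 10 d |
| theta | 0.800 equiv | 6.00 equiv |  | 10 d |
| delta | 0.800 equiv | 12.0 equiv |  | 10 d |

| run | time / d | electrophile / % | target / % |
|---|---|---|---|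
| north-east | 0.250 | 89.7 | 9.7 |
| north-east | 0.833 | 75.5 | 20.8 |
| north-east | 1.25 | 69.9 | 25.0 |
| north-east | 2.00 | 61.0 | 28.2 |
| north-east | 3.00 | 55.7 | 27.8 |
| north-east | 4.00 | 51.5 | 27.1 |
| north-east | 5.00 | 48.1 | 25.1 |
| south | 0.417 | 83.4 | 14.3 |
| south | 0.625 | 80.1 | 19.0 |
| south | 0.833 | 76.2 | 20.8 |
| south | 1.25 | 68.7 | 25.0 |
| south | 2.00 | 62.8 | 29.0 |
| south | 3.00 | 54.6 | 29.2 |
| south | 5.00 | 46.4 | 25.9 |

(each reading ± 0.5 percentage points)

1. part of the electrophile that has reacted at the end, zeta
2. part of the electrophile that has reacted at the end, theta
3. part of the electrophile that has reacted at the end, delta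
4. what raising the equivalents of free base from its lowest to its highest value here does to the part of the electrophile that has reacted (changes below 5 percentage points count as none) (it rises / it falls / no change)

Suppose, as my own reckoning, that each target made comes with one acid set free, which takes a second nucleophile out at once, and that each target lost takes one electrophile with it. Reacted electrophile plus standing target then counts the nucleophile gone. The charge minus that sum, 3.00% as read in the north-east run at 5.00 d, is the free nucleophile left, in percent of the electrophile charged and with the scatter of the readings in it; the south run reads 0.500%. Further loss of electrophile is then taken to follow [electrophile][target].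

From above, within this supposition target stops at zero, so the count puts a ceiling of 80.0% on the reacted part. The north-east gain reads smaller from day to day, so its last daily gain held to the end adds 17 points to the 51.9% read there, which brings the estimated ceiling down to 68.9%. From below, at that ceiling the product [electrophile][target] would be 0.247 of its value at 4.00 d, and the daily gain held at that fraction gives an estimated floor of 56.1%.

The forecast gives 61%, 61% and 61% for zeta, theta and delta, each from 55% to 68%, with no change: “the rate looks zero-order in base”. Its 61% lies inside my bracket.

The flasks give 63.3%, 63.8% and 64.5%, a change of 1.2 points, so no change.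

    electrophile + nucleophile → acid set free + target (k = 1.23 M⁻¹ h⁻¹)
    nucleophile + acid set free ⇌ protonated nucleophile, settled at all times (K = 79000 M⁻¹)
    acid set free + free base ⇌ salt of the base (K = 22.4 M⁻¹, k = 36.1 M⁻¹ h⁻¹)
    acid set free + target → side product A (k = 14.5 M⁻¹ h⁻¹)
    electrophile + target → side product B (k = 0.354 M⁻¹ h⁻¹)

Zeta ends with the count at 0.526% of the electrophile charged, beside a simulated free nucleophile of 2.52%. That is 3.1% of its own charge, less than the 37% of the charged electrophile still there, and the nucleophile is the limiting reagent in zeta. The neighbour at 5.0 mM of electrophile, same equivalents and time, reacts 42.1% and holds 28.0% of target. Its count is 9.84%, and its simulated free nucleophile is 11.1% of the electrophile charged.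

(The numbers in the tables are calculated with constants of no real substance, and the scatter is random.)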